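**Retrosynthetic overview**
1. Target 18 ⇒ the furan ring of the benzofuran is closed last: the C3–C3a bond joins the nucleophilic C4–H carbon of 2-geranylresorcinol 6 to the α-carbon of α-chloroketone 16, which acts as an enolonium equivalent (two normally nucleophilic carbons are joined); C7a–O cyclodehydration follows in the same flask.
2. 16 ⇐ methyl ester 14 by chloromethyllithium homologation.
3. 14 (dihydrofuran ring, the only stereocentre) ⇐ prenyl arene 11 by Shi epoxidation and 5-exo phenoxide opening with inversion.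
4. 11 ⇐ methyl 3,5-dihydroxybenzoate 7 (C2 bromination, acetylation, Stille prenylation); 6 ⇐ resorcinol 1 (MOM-directed ortho-lithiation, geranylation, deprotection).
5. Ring order: dihydrofuran ring of the aryl fragment first (step 6), benzofuran furan ring last (step 8); both benzene rings are bought.

Assumption: the target is the (S)-isomer at C2 of the dihydrobenzofuran with an E-geranyl chain, as the SMILES encodes; geranyl bromide and the prenylstannane 10 are purchased.

**Route**

Step 1
Reactants: 1 resorcinol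
Product: 2 1,3-bis(methoxymethoxy)benzene
Conditions: NaH (2.4 equiv), DMF, 0 °C; MOMCl (2.4 equiv), 0 °C → rt
Reagents that add atoms: chloromethyl methyl ether, COCCl
Why: Williamson-type O-alkylation of the bis-phenoxide (MOM protection) installs the two acetal ethers that direct the lithiation of step 2.

Step 2
Reactants: 2 1,3-bis(methoxymethoxy)benzene; 3 geranyl bromide
Product: 5 2-[(2E)-3,7-dimethylocta-2,6-dien-1-yl]-1,3-bis(methoxymethoxy)benzene, via aryllithium 4 (not isolated)
Conditions: n-BuLi (1.1 equiv), THF, 0 °C → rt, 1 h; then CuI (10 mol %), 3, −78 °C → rt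
Reagents that add atoms: none
Why: Directed ortho-metalation, in which both OMOM groups steer n-BuLi to C2, followed by SN2 displacement of the primary allylic bromide, which keeps the E-alkene.

Step 3
Reactants: 5 2-[(2E)-3,7-dimethylocta-2,6-dien-1-yl]-1,3-bis(methoxymethoxy)benzene
Product: 6 2-[(2E)-3,7-dimethylocta-2,6-dien-1-yl]benzene-1,3-diol (2-geranylresorcinol)
Conditions: aq. HCl (2 M, cat.), MeOH, 40 °C
Reagents that add atoms: none
Why: Acid-catalysed acetal exchange with methanol (MOM deprotection) is mild enough to leave both trisubstituted alkenes uncyclised.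

Step 4
Reactants: 7 methyl 3,5-dihydroxybenzoate
Product: 9 methyl 3,5-diacetoxy-2-bromobenzoate, via bromodiol 8 (not isolated)
Conditions: NBS (1.0 equiv), MeCN, −20 → 0 °C; then Ac2O (3 equiv), pyridine, 4-(dimethylamino)pyridine (5 mol %), rt
Reagents that add atoms: N-bromosuccinimide, O=C1CCC(=O)N1Br; acetic anhydride, CC(=O)OC(C)=O
Why: Electrophilic aromatic bromination goes to C2 (para to one hydroxyl and ortho to the other, as in the 4-bromination of resorcinol) and not to the more hindered C4 between the hydroxyls, and acetylation then masks both phenols.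

Step 5
Reactants: 9 methyl 3,5-diacetoxy-2-bromobenzoate; 10 tributyl(3-methylbut-2-en-1-yl)stannane
Product: 11 methyl 3,5-diacetoxy-2-(3-methylbut-2-en-1-yl)benzoate
Conditions: Pd(PPh3)4 (5 mol %), DMF, 95 °C
Reagents that add atoms: none
Why: Stille coupling of the ester-activated aryl bromide with the prenylstannane gives the linear prenyl arene under neutral conditions that aryl acetates tolerate.

Step 6
Reactants: 11 methyl 3,5-diacetoxy-2-(3-methylbut-2-en-1-yl)benzoate
Product: 14 methyl (2S)-6-hydroxy-2-(2-hydroxypropan-2-yl)-2,3-dihydro-1-benzofuran-4-carboxylate, via epoxide diacetate 12 (not isolated), via epoxy diphenol 13 (not isolated)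
Conditions: 1,2:4,5-di-O-isopropylidene-β-D-erythro-2,3-hexodiulo-2,6-pyranose (30 mol %), KHSO5 (as 2KHSO5·KHSO4·K2SO4), K2CO3, Bu4NHSO4 (cat.), MeCN–CH2(OMe)2–aq. Na2B4O7 buffer, pH 10.5, −5 °C; then MeOH, K2CO3, rt
Reagents that add atoms: potassium peroxymonosulfate, [K+].[O-]S(=O)(=O)OO
Why: Shi asymmetric epoxidation by the D-fructose-derived dioxirane (spiro transition state) gives the (R)-epoxide, and after methanolysis of the acetates the ortho-phenoxide opens it 5-exo at the secondary carbon with SN2 inversion, which sets the (S)-centre.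

Step 7
Reactants: 14 methyl (2S)-6-hydroxy-2-(2-hydroxypropan-2-yl)-2,3-dihydro-1-benzofuran-4-carboxylate
Product: 16 2-chloro-1-[(2S)-6-hydroxy-2-(2-hydroxypropan-2-yl)-2,3-dihydro-1-benzofuran-4-yl]ethan-1-one, via lithium hemiketal 15 (not isolated)
Conditions: MeLi·LiBr (2.0 equiv), THF, −78 °C; then ICH2Cl (3 equiv), MeLi·LiBr (3 equiv, slow addition), −78 °C; sat. aq. NH4Cl, −78 °C → rt
Reagents that add atoms: chloroiodomethane, ClCI
Why: Chloromethyllithium (carbenoid) homologation of an ester, in which the two hydroxyls are first converted to lithium salts and the tetrahedral lithium hemiketal survives at −78 °C, so it collapses to the α-chloroketone only on quench without over-addition.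

Step 8
Reactants: 6 2-[(2E)-3,7-dimethylocta-2,6-dien-1-yl]benzene-1,3-diol; 16 2-chloro-1-[(2S)-6-hydroxy-2-(2-hydroxypropan-2-yl)-2,3-dihydro-1-benzofuran-4-yl]ethan-1-one
Product: 18 (2S)-4-{7-[(2E)-3,7-dimethylocta-2,6-dien-1-yl]-6-hydroxy-1-benzofuran-2-yl}-2-(2-hydroxypropan-2-yl)-2,3-dihydro-1-benzofuran-6-ol, via ketone 17 (not isolated)
Conditions: 6 (2 equiv), neutral Al2O3 (activity grade 1, large excess), xylenes, 130 °C, N2
Reagents that add atoms: none
Why: Alumina-promoted Friedel–Crafts-type ortho C-alkylation of a phenol by an α-haloketone followed by cyclodehydration (a known one-pot 2-arylbenzofuran synthesis): the α-carbon of 16 is attacked by C4 of surface-bound 6 (ortho to one hydroxyl, para to the other, the only activated open site), the adjacent hydroxyl then condenses with the ketone, and the stereocentre is not touched.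

**Compound list**
1 | resorcinol | Oc1cccc(O)c1 | starting material
2 | 1,3-bis(methoxymethoxy)benzene | COCOc1cccc(OCOC)c1 | intermediate
3 | geranyl bromide, (2E)-1-bromo-3,7-dimethylocta-2,6-diene | CC(C)=CCC/C(C)=C/CBr | starting material
4 | [2,6-bis(methoxymethoxy)phenyl]lithium | [Li]c1c(OCOC)cccc1OCOC | intermediate
5 | 2-[(2E)-3,7-dimethylocta-2,6-dien-1-yl]-1,3-bis(methoxymethoxy)benzene | CC(C)=CCC/C(C)=C/Cc1c(OCOC)cccc1OCOC | intermediate
6 | 2-[(2E)-3,7-dimethylocta-2,6-dien-1-yl]benzene-1,3-diol (2-geranylresorcinol) | CC(C)=CCC/C(C)=C/Cc1c(O)cccc1O | intermediate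
7 | methyl 3,5-dihydroxybenzoate | COC(=O)c1cc(O)cc(O)c1 | starting material
8 | methyl 2-bromo-3,5-dihydroxybenzoate | COC(=O)c1cc(O)cc(O)c1Br | intermediate
9 | methyl 3,5-diacetoxy-2-bromobenzoate | COC(=O)c1cc(OC(C)=O)cc(OC(C)=O)c1Br | intermediate
10 | tributyl(3-methylbut-2-en-1-yl)stannane | CCCC[Sn](CCCC)(CCCC)CC=C(C)C | starting material
11 | methyl 3,5-diacetoxy-2-(3-methylbut-2-en-1-yl)benzoate | COC(=O)c1cc(OC(C)=O)cc(OC(C)=O)c1CC=C(C)C | intermediate
12 | methyl 3,5-diacetoxy-2-{[(2R)-3,3-dimethyloxiran-2-yl]methyl}benzoate | COC(=O)c1cc(OC(C)=O)cc(OC(C)=O)c1C[C@H]1OC1(C)C | intermediate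
13 | methyl 2-{[(2R)-3,3-dimethyloxiran-2-yl]methyl}-3,5-dihydroxybenzoate | COC(=O)c1cc(O)cc(O)c1C[C@H]1OC1(C)C | intermediate
14 | methyl (2S)-6-hydroxy-2-(2-hydroxypropan-2-yl)-2,3-dihydro-1-benzofuran-4-carboxylate | COC(=O)c1cc(O)cc2c1C[C@@H](C(C)(C)O)O2 | intermediate
15 | trilithium salt of the chloromethyl methyl hemiketal of 14 (hemiketal carbon unassigned) | COC(O[Li])(CCl)c1cc(O[Li])cc2c1C[C@@H](C(C)(C)O[Li])O2 | intermediate
16 | 2-chloro-1-[(2S)-6-hydroxy-2-(2-hydroxypropan-2-yl)-2,3-dihydro-1-benzofuran-4-yl]ethan-1-one | O=C(CCl)c1cc(O)cc2c1C[C@@H](C(C)(C)O)O2 | intermediate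
17 | 2-{2,4-dihydroxy-3-[(2E)-3,7-dimethylocta-2,6-dien-1-yl]phenyl}-1-[(2S)-6-hydroxy-2-(2-hydroxypropan-2-yl)-2,3-dihydro-1-benzofuran-4-yl]ethan-1-one | CC(C)=CCC/C(C)=C/Cc1c(O)ccc(CC(=O)c2cc(O)cc3c2C[C@@H](C(C)(C)O)O3)c1O | intermediate
18 | (2S)-4-{7-[(2E)-3,7-dimethylocta-2,6-dien-1-yl]-6-hydroxy-1-benzofuran-2-yl}-2-(2-hydroxypropan-2-yl)-2,3-dihydro-1-benzofuran-6-ol | CC(C)=CCC/C(C)=C/Cc1c(O)ccc2cc(-c3cc(O)cc4c3C[C@@H](C(C)(C)O)O4)oc12 | target

**Count**
Total steps: 8. Longest linear sequence: 5 steps (steps 4–8 from methyl 3,5-dihydroxybenzoate 7); the other branch is steps 1–3 plus step 8.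

**Three steps most likely to fail**

Step 8 is the riskiest. O-alkylation would lead to the 3-aryl isomer, double alkylation of 6 is possible, the chloride is less reactive than the bromides usually used, and hot alumina may cyclise the geranyl phenol or dehydrate the tertiary alcohol. The fallback sets out from 5 and 16 and replaces the C–H alkylation by a cross-coupling of a pre-metalated arene with the same α-chloroketone. Compound 5 is lithiated at C4, ortho to OMOM (n-BuLi, N,N,N′,N′-tetramethylethylenediamine, THF, 0 °C), quenched with B(OMe)3 and hydrolysed to {3-[(2E)-3,7-dimethylocta-2,6-dien-1-yl]-2,4-bis(methoxymethoxy)phenyl}boronic acid F1. Suzuki–Miyaura coupling of F1 at the C–Cl bond of 16 (Pd(OAc)2, tri(1-naphthyl)phosphine, K3PO4, THF–H2O, rt) gives 2-{3-[(2E)-3,7-dimethylocta-2,6-dien-1-yl]-2,4-bis(methoxymethoxy)phenyl}-1-[(2S)-6-hydroxy-2-(2-hydroxypropan-2-yl)-2,3-dihydro-1-benzofuran-4-yl]ethan-1-one F2. HCl in MeOH at 40 °C removes both MOM groups, so the fallback comes back to the route at 17, which cyclodehydrates under the same acid to 18.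

Step 7 is the second risk. The carbenoid is unstable, the substrate carries two acidic hydroxyls, and the product can alkylate its own phenoxide if the quench is not cold. The fallback sets out from 14 and builds the chloromethyl ketone through a sulfur ylide instead of a carbenoid. Ester 14 is acylated by dimethylsulfoxonium methylide (Me3S(O)I, KOt-Bu, 4 equiv, THF, 65 °C) to give the stable keto sulfoxonium ylide 2-(dimethyl-oxo-λ6-sulfanylidene)-1-[(2S)-6-hydroxy-2-(2-hydroxypropan-2-yl)-2,3-dihydro-1-benzofuran-4-yl]ethan-1-one F3. Protonation and chloride displacement of dimethyl sulfoxide (LiCl, methanesulfonic acid, THF, 60 °C) then deliver 16, where the fallback comes back to the route.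

Step 6 is the third risk. The aryl acetates may hydrolyse at pH 10.5 before the alkene is epoxidised, which exposes a phenoxide to the oxidant, and the enantiomeric excess for a benzylic prenyl group may fall short (14 can be recrystallised to raise it). The fallback sets out from 11 and uses dihydroxylation in place of epoxidation. Asymmetric dihydroxylation at near-neutral pH (K2OsO2(OH)4 cat., hydroquinine 1,4-phthalazinediyl diether (DHQ)2PHAL, N-methylmorpholine N-oxide, acetone–H2O, 0 °C) gives methyl 3,5-diacetoxy-2-[(2S)-2,3-dihydroxy-3-methylbutyl]benzoate F4. Selective mesylation of the secondary hydroxyl (MsCl, Et3N, CH2Cl2, −20 °C) gives methyl 3,5-diacetoxy-2-[(2S)-3-hydroxy-2-(methanesulfonyloxy)-3-methylbutyl]benzoate F5. NaH in THF at 0 °C closes the epoxide by attack of the tertiary alkoxide with inversion while the acetates are still in place, so the fallback comes back to the route at the (R)-epoxide 12, which is methanolysed to 14 as in step 6.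

**Further compounds**
F1 | step 8 | {3-[(2E)-3,7-dimethylocta-2,6-dien-1-yl]-2,4-bis(methoxymethoxy)phenyl}boronic acid | CC(C)=CCC/C(C)=C/Cc1c(OCOC)ccc(B(O)O)c1OCOC
F2 | step 8 | 2-{3-[(2E)-3,7-dimethylocta-2,6-dien-1-yl]-2,4-bis(methoxymethoxy)phenyl}-1-[(2S)-6-hydroxy-2-(2-hydroxypropan-2-yl)-2,3-dihydro-1-benzofuran-4-yl]ethan-1-one | CC(C)=CCC/C(C)=C/Cc1c(OCOC)ccc(CC(=O)c2cc(O)cc3c2C[C@@H](C(C)(C)O)O3)c1OCOC
F3 | step 7 | 2-(dimethyl-oxo-λ6-sulfanylidene)-1-[(2S)-6-hydroxy-2-(2-hydroxypropan-2-yl)-2,3-dihydro-1-benzofuran-4-yl]ethan-1-one | CS(C)(=O)=CC(=O)c1cc(O)cc2c1C[C@@H](C(C)(C)O)O2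
F4 | step 6 | methyl 3,5-diacetoxy-2-[(2S)-2,3-dihydroxy-3-methylbutyl]benzoate | COC(=O)c1cc(OC(C)=O)cc(OC(C)=O)c1C[C@H](O)C(C)(C)O
F5 | step 6 | methyl 3,5-diacetoxy-2-[(2S)-3-hydroxy-2-(methanesulfonyloxy)-3-methylbutyl]benzoate | COC(=O)c1cc(OC(C)=O)cc(OC(C)=O)c1C[C@H](OS(C)(=O)=O)C(C)(C)O
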